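**Plan**

1. Numbering: rings A/B are C1–C10, the chain is C11–C15, the butenolide is O–C16H–C17(CH3)=C18H–C19(=O). Ring methyls and the carboxyl are named by the carbon that bears them. Starting materials are larixol (1) and 3-methylfuran (2).
2. Retrosynthesis: cut the lactone O–C19 bond and return C16–H to a ketone. This gives a (Z)-4-oxo-2-enoic acid (C16–C19), the open form of a 16-hydroxybutenolide, which comes from a 2,3-disubstituted furan. Then cut C15–C16 (allyl–furyl), and take the 4α-carboxyl, the 8α-OH and the C13=C14 alkene back to larixol.
3. Enabling feature: C16 is the only stereocentre outside rings A/B and lies six bonds from C9. It is the carbonyl carbon of that oxo acid, and both lactol epimers open to one form that is planar at C16. A reductase can therefore set C16, and the butenolide ring then closes by itself.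
4. Forward: rings A/B come from larixol. A temporary γ-lactone (4α-C=O to 6α-O) is made by remote oxidation. The side chain is transposed to the E-allylic acetate and joined to the furan at C15–C16. The furan is photo-oxygenated and the butenolide ring is closed last.
5. Stereochemistry: C5, C6, C9 and C10 are those of larixol. C8 comes from α-face epoxidation and hydride opening. C4 comes from a 1,5-hydrogen transfer that can reach only the 4α-methyl. The 13E alkene comes from a chair-like acetate transposition. C16 comes from the enzyme.

Key step: step 14

Assumption: the free 6α-hydroxy-4α-carboxylic acid is taken not to re-close to the γ-lactone at pH 3–4 and 0–25 °C, since the target itself is this free hydroxy acid.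

**Route**

Step 1
Reactants: 1 larixol
Product: 3 larixol 8-spiro-epoxide (epoxide oxygen α on C8)
Conditions: mCPBA (1.1 equiv), NaHCO3, CH2Cl2, 0 °C
Reagents that add atoms: 3-chloroperbenzoic acid, O=C(OO)c1cccc(Cl)c1
Why: Prilezhaev epoxidation in which the 1,1-disubstituted C8=CH2 alkene should react ahead of the monosubstituted vinyl group, the peracid approaching the α face because the axial 10β-methyl shields the β face, which sets C8 with its oxygen α.

Step 2
Reactants: 3 larixol 8-spiro-epoxide
Product: 4 (13S)-labd-14-ene-6α,8α,13-triol
Conditions: LiAlH4, THF, 0 °C → reflux; aq. NaOH work-up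
Reagents that add atoms: none
Why: epoxide reduction by SN2 hydride attack at the unhindered epoxide CH2, which becomes the 8β-methyl while the C8–O bond, and with it the 8α configuration, is not touched.

Step 3
Reactants: 4 (13S)-labd-14-ene-6α,8α,13-triol
Product: 5 6α-nitrite ester of triol 4
Conditions: NOCl (1.05 equiv), pyridine, −20 °C, dark
Reagents that add atoms: nitrosyl chloride, O=NCl
Why: O-nitrosation (nitrite ester formation) should be fast at the secondary 6α-hydroxyl and slow at the two hindered tertiary hydroxyls, so one equivalent should give the 6-mononitrite, which is used crude.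

Step 4
Reactants: 5 6α-nitrite ester of triol 4
Product: 7 4α-(hydroxyiminomethyl) triol (oxime), via 4α-nitrosomethyl triol 6 (not isolated)
Conditions: hν (Hg lamp, Pyrex), toluene, 10 °C, Ar; then i-PrOH, reflux
Reagents that add atoms: none
Why: Barton nitrite photolysis, in which O–NO homolysis gives the 6α-alkoxyl radical, this radical takes a hydrogen from the 4α-methyl through a six-membered transition state (the equatorial 6α-oxygen and the equatorial 4α-methyl are peri to each other, whereas the 4β- and 10β-methyls are out of reach), NO recombines at the new primary radical and the nitroso compound tautomerises to the oxime, so that C4 becomes a stereocentre with the oxidised carbon α.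

Step 5
Reactants: 7 4α-(hydroxyiminomethyl) triol (oxime)
Product: 9 6α,4α-lactol (cyclic hemiacetal C4–CH(OH)–O–C6), via 4α-formyl triol 8 (not isolated)
Conditions: NaNO2, AcOH/H2O (9:1), 10 °C
Reagents that add atoms: water, O
Why: nitrosative deoximation (nitrous acid N-nitrosates the oxime, water adds and N2O leaves) should free the aldehyde, which the neighbouring 6α-hydroxyl captures as the five-membered hemiacetal.

Step 6
Reactants: 9 6α,4α-lactol
Product: 10 γ-lactone diol (C4–C(=O)–O–C6 lactone with free 8α- and 13-hydroxyls)
Conditions: TEMPO (cat.), PhI(OAc)2, CH2Cl2, 20 °C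
Reagents that add atoms: none
Why: oxoammonium (TEMPO) oxidation of a lactol to the lactone, a reaction to which tertiary alcohols and the vinyl group are inert.

Step 7
Reactants: 10 γ-lactone diol
Product: 11 lactone 8α,13-diacetate
Conditions: AcCl, PhNMe2, CH2Cl2, 0 → 20 °C
Reagents that add atoms: acetyl chloride, CC(=O)Cl
Why: acylation of hindered tertiary alcohols with acetyl chloride and a weak arylamine base, established for 8,13-dihydroxylabdanes, in which the 13-acetate arms the side chain and the 8-acetate keeps the 8-oxygen from closing onto C13 in the later allyl chemistry.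

Step 8
Reactants: 11 lactone 8α,13-diacetate
Product: 12 lactone (13E)-8α,15-diacetate (primary allylic acetate)
Conditions: PdCl2(MeCN)2 (5 mol %), THF, 20 °C
Reagents that add atoms: none
Why: [3,3]-sigmatropic allylic acetate transposition catalysed by divalent palladium (cyclisation-induced rearrangement through a six-membered acetoxonium intermediate) moves the acetate from C13 to C15 and forms the more substituted C13=C14 alkene, the chair placing the bulky C12 chain equatorial so that the E isomer should prevail, any Z isomer being removed on AgNO3-impregnated silica.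

Step 9
Reactants: 2 3-methylfuran
Product: 13 2-bromo-3-methylfuran
Conditions: NBS, DMF, −20 → 20 °C, dark
Reagents that add atoms: N-bromosuccinimide, O=C1CCC(=O)N1Br
Why: electrophilic aromatic bromination should go to the α-position next to the methyl group, whose σ-complex carries positive charge on the methyl-bearing carbon, and the labile bromide is used at once.

Step 10
Reactants: 13 2-bromo-3-methylfuran
Product: 15 tributyl(3-methylfuran-2-yl)stannane, via 2-lithio-3-methylfuran 14 (not isolated)
Conditions: n-BuLi, THF, −78 °C; then Bu3SnCl, −78 → 20 °C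
Reagents that add atoms: tributyltin chloride, CCCC[Sn](Cl)(CCCC)CCCC
Why: bromine–lithium exchange fixes the metal at C2 without the regiochemical ambiguity of direct deprotonation, and the furyllithium is trapped by the tin electrophile.

Step 11
Reactants: 12 lactone (13E)-8α,15-diacetate; 15 tributyl(3-methylfuran-2-yl)stannane
Product: 16 furan lactone 8-acetate (3-methylfuran-2-yl on C15)
Conditions: Pd(dba)2 (5 mol %), LiCl (3 equiv), DMF, 20 → 40 °C
Reagents that add atoms: none
Why: Stille coupling of an allylic acetate, in which zerovalent palladium ionises the primary acetate to a π-allyl complex, the electron-rich furylstannane transmetalates and reductive elimination at the unsubstituted CH2 terminus forms C15–C16 with the E alkene kept, while the lactone and the tertiary acetate are not touched.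

Step 12
Reactants: 16 furan lactone 8-acetate
Product: 18 furan dihydroxy acid (6α,8α-diol with 4α-CO2H), via potassium carboxylate 17 (not isolated)
Conditions: KOH, MeOH/H2O, reflux; then 1 M HCl to pH 4, 0 °C
Reagents that add atoms: potassium hydroxide, [K+].[OH-]
Why: saponification cleaves the tertiary 8-acetate and opens the γ-lactone at its acyl carbon, the furan and the skipped diene being inert to base, and cold acidification to pH 4 should only free the acid.

Step 13
Reactants: 18 furan dihydroxy acid
Product: 20 16-hydroxybutenolide (lactol as both C16 epimers), via furan endoperoxide 19 (not isolated)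
Conditions: O2, tetraphenylporphyrin (cat.), hν (visible), i-Pr2NEt, CH2Cl2, −78 °C
Reagents that add atoms: oxygen, O=O
Why: singlet oxygen adds across C16 and C19 of the furan in a [4+2] cycloaddition far faster than it attacks the trisubstituted alkene, and the amine removes the one bridgehead hydrogen (on C19) in a Kornblum–DeLaMare fragmentation, which gives the C19 carbonyl and the C16 hemiketal.

Step 14
Reactants: 20 16-hydroxybutenolide
Product: 23 CNP0387770.1, via (Z)-16-oxo acid 21 (not isolated), via (16R)-hydroxy acid 22 (not isolated)
Conditions: ketoreductase ((R)-selective, chosen from a panel), NADP+ (cat.), i-PrOH (10 vol %), phosphate buffer pH 7.0, 30 °C; then H3PO4 to pH 3, EtOAc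
Reagents that add atoms: none
Why: Proposed new method: at pH 7 both epimers of lactol 20 open to the dianion of oxo acid 21, which is planar at C16; the ketoreductase transfers hydride from NADPH (regenerated from isopropanol) to one face of the C16 carbonyl, and the (16R)-(Z)-4-hydroxy-2-enoic acid 22 cyclises on acidification by acyl substitution of the C16 oxygen at C19. The closest known reactions are ketoreductase reductions of γ-keto acids and esters that end in γ-lactones and the borohydride reduction of 5-hydroxybutenolides to butenolides; an enzymatic version on a (Z)-4-oxo-2-enoic acid has not been shown. The butenolide ring closes in the 5-exo-trig mode, and the Z alkene, fixed since the furan stage, holds the hydroxyl next to the carboxyl so that no activation is needed. C16 is controlled by the enzyme active site alone, because the nearest ring stereocentre is six bonds away and cannot bias the ketone faces; an enzyme with the (R) preference has to be found by screening. The step needs selectivity for the ketone over the conjugated C17=C18 bond and must neither move the β,γ C13=C14 alkene nor epimerise C16 afterwards, which the hydride specificity of a ketoreductase and neutral pH at 30 °C should secure. Because both lactol epimers drain into 21, the reduction is a dynamic process that can use all of the material.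

**Compound list**

1 | larixol ((13S)-labdane-6α,13-diol with exocyclic C8=CH2 and C14=C15 vinyl) | C=C[C@@](C)(O)CC[C@@H]1[C@@]2(C)CCCC(C)(C)[C@@H]2[C@@H](O)CC1=C | starting material
2 | 3-methylfuran | Cc1ccoc1 | starting material
3 | larixol 8-spiro-epoxide (epoxide oxygen α on C8, epoxide CH2 β) | C=C[C@@](C)(O)CC[C@@H]1[C@@]2(C)CCCC(C)(C)[C@@H]2[C@@H](O)C[C@]13CO3 | intermediate
4 | (13S)-labd-14-ene-6α,8α,13-triol (8β-methyl) | C=C[C@@](C)(O)CC[C@@H]1[C@@]2(C)CCCC(C)(C)[C@@H]2[C@@H](O)C[C@@]1(C)O | intermediate
5 | 6α-nitrite ester of triol 4 | C=C[C@@](C)(O)CC[C@@H]1[C@@]2(C)CCCC(C)(C)[C@@H]2[C@@H](ON=O)C[C@@]1(C)O | intermediate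
6 | 4α-nitrosomethyl triol (4α-CH2–N=O, 4β-CH3; not isolated) | C=C[C@@](C)(O)CC[C@@H]1[C@@]2(C)CCC[C@@](C)(CN=O)[C@@H]2[C@@H](O)C[C@@]1(C)O | intermediate
7 | 4α-(hydroxyiminomethyl) triol (oxime, geometry not fixed) | C=C[C@@](C)(O)CC[C@@H]1[C@@]2(C)CCC[C@@](C)(C=NO)[C@@H]2[C@@H](O)C[C@@]1(C)O | intermediate
8 | 4α-formyl triol (not isolated) | C=C[C@@](C)(O)CC[C@@H]1[C@@]2(C)CCC[C@@](C)(C=O)[C@@H]2[C@@H](O)C[C@@]1(C)O | intermediate
9 | 6α,4α-lactol (cyclic hemiacetal C4–CH(OH)–O–C6, both epimers at the acetal carbon; 8α,13-diol) | C=C[C@@](C)(O)CC[C@@H]1[C@@]2(C)CCC[C@@](C)(C(O)O3)[C@@H]2[C@@H]3C[C@@]1(C)O | intermediate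
10 | γ-lactone diol (C4–C(=O)–O–C6 lactone; (13S)-8α,13-diol; C14=C15 vinyl) | C=C[C@@](C)(O)CC[C@@H]1[C@@]2(C)CCC[C@@](C)(C(=O)O3)[C@@H]2[C@@H]3C[C@@]1(C)O | intermediate
11 | lactone 8α,13-diacetate | C=C[C@@](C)(OC(C)=O)CC[C@@H]1[C@@]2(C)CCC[C@@](C)(C(=O)O3)[C@@H]2[C@@H]3C[C@@]1(C)OC(C)=O | intermediate
12 | lactone (13E)-8α,15-diacetate (primary allylic acetate at C15) | CC(=O)OC/C=C(\C)CC[C@@H]1[C@@]2(C)CCC[C@@](C)(C(=O)O3)[C@@H]2[C@@H]3C[C@@]1(C)OC(C)=O | intermediate
13 | 2-bromo-3-methylfuran | Cc1ccoc1Br | intermediate
14 | 2-lithio-3-methylfuran (not isolated) | Cc1ccoc1[Li] | intermediate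
15 | tributyl(3-methylfuran-2-yl)stannane | CCCC[Sn](CCCC)(CCCC)c1occc1C | intermediate
16 | furan lactone 8-acetate (3-methylfuran-2-yl on C15, 13E) | Cc1ccoc1C/C=C(\C)CC[C@@H]1[C@@]2(C)CCC[C@@](C)(C(=O)O3)[C@@H]2[C@@H]3C[C@@]1(C)OC(C)=O | intermediate
17 | potassium 4α-carboxylate of 18 (not isolated) | Cc1ccoc1C/C=C(\C)CC[C@@H]1[C@@]2(C)CCC[C@@](C)(C(=O)[O-])[C@@H]2[C@@H](O)C[C@@]1(C)O.[K+] | intermediate
18 | furan dihydroxy acid (6α,8α-diol, 4α-CO2H, 13E, 3-methylfuran-2-yl on C15) | Cc1ccoc1C/C=C(\C)CC[C@@H]1[C@@]2(C)CCC[C@@](C)(C(=O)O)[C@@H]2[C@@H](O)C[C@@]1(C)O | intermediate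
19 | furan endoperoxide (O–O bridge from C16 to C19; not isolated) | CC1=CC2OOC1(C/C=C(\C)CC[C@@H]3[C@@]4(C)CCC[C@@](C)(C(=O)O)[C@@H]4[C@@H](O)C[C@@]3(C)O)O2 | intermediate
20 | 16-hydroxybutenolide (lactol, both C16 epimers) | CC1=CC(=O)OC1(O)C/C=C(\C)CC[C@@H]1[C@@]2(C)CCC[C@@](C)(C(=O)O)[C@@H]2[C@@H](O)C[C@@]1(C)O | intermediate
21 | (Z)-16-oxo acid, open form of 20 (not isolated) | O=C(O)/C=C(C)\C(=O)C/C=C(\C)CC[C@@H]1[C@@]2(C)CCC[C@@](C)(C(=O)O)[C@@H]2[C@@H](O)C[C@@]1(C)O | intermediate
22 | (16R)-(Z)-16-hydroxy acid (not isolated) | O=C(O)/C=C(C)\[C@H](O)C/C=C(\C)CC[C@@H]1[C@@]2(C)CCC[C@@](C)(C(=O)O)[C@@H]2[C@@H](O)C[C@@]1(C)O | intermediate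
23 | CNP0387770.1 | CC1=CC(=O)O[C@@H]1C/C=C(\C)CC[C@@H]1[C@@]2(C)CCC[C@@](C)(C(=O)O)[C@@H]2[C@@H](O)C[C@@]1(C)O | target

**Count**

Total steps: 14. Longest linear sequence: 12 steps (steps 1–8 and 11–14 from larixol); the furan branch (steps 9–10) joins at step 11.

**Steps most likely to fail**

Step 14 (the proposed new method). The panel may hold no enzyme that accepts the bulky dianionic oxo acid or that reduces the required face. During long incubations the C13=C14 alkene could drift into conjugation with the C16 ketone, or the conjugated C17=C18 bond could be reduced by contaminating ene-reductase activity. The fallback uses known chemistry and sets out from lactol 20. Its open keto carboxylate is reduced with NaBH4 in aqueous NaHCO3/THF at 0 °C and the mixture is acidified to pH 3. This is the established borohydride route from 5-hydroxybutenolides to butenolides, and it should give 23 together with its (16S)-epimer F1. The two are separated by preparative HPLC on a polysaccharide chiral phase, and the route is rejoined at 23.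

Step 4. β-Scission of the 6α-alkoxyl radical (C5–C6 cleavage to a tertiary radical), or simple return to the alcohol, may outrun the 1,5-hydrogen transfer. The fallback sets out from triol 4 and replaces the radical relay by a biocatalytic C–H oxidation. A fungal whole-cell hydroxylation of the kind known to oxidise the 4α-methyl of sclareol-type labdanes (Cunninghamella or Mucor strains, chosen by screening) should give the 4α-hydroxymethyl tetraol F2. Oxidation of F2 with TEMPO/PhI(OAc)2 takes the primary alcohol to the aldehyde, which closes to lactol 9 and is oxidised on to lactone 10. The route is rejoined at 10, and steps 3–6 are bypassed.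

Step 11. Slow transmetalation may let the π-allyl complex lose a β-hydrogen to a diene or equilibrate its geometry, which erodes the E alkene. Protodestannylation of the furylstannane may also starve the coupling. The fallback reverses the polarity of the partners and sets out from allylic acetate 12. Borylation with bis(pinacolato)diboron and Pd2(dba)3 (zerovalent palladium) in DMSO at 50 °C should give the allyl pinacolboronate F3. Suzuki–Miyaura coupling of F3 with bromofuran 13 under conditions known to give the linear allyl–aryl product (palladium diacetate, a bulky biarylphosphine, K3PO4, aqueous THF, 40 °C) rejoins the route at 16.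

**Further compounds**

F1 | step 14 | (16S)-epimer of the target | CC1=CC(=O)O[C@H]1C/C=C(\C)CC[C@@H]1[C@@]2(C)CCC[C@@](C)(C(=O)O)[C@@H]2[C@@H](O)C[C@@]1(C)O
F2 | step 4 | 4α-hydroxymethyl tetraol ((13S)-6α,8α,13-triol with 4α-CH2OH) | C=C[C@@](C)(O)CC[C@@H]1[C@@]2(C)CCC[C@@](C)(CO)[C@@H]2[C@@H](O)C[C@@]1(C)O
F3 | step 11 | (13E)-allyl pinacolboronate of the lactone 8-acetate (Bpin on C15) | CC1(C)OB(C/C=C(\C)CC[C@@H]2[C@@]3(C)CCC[C@@](C)(C(=O)O4)[C@@H]3[C@@H]4C[C@@]2(C)OC(C)=O)OC1(C)C
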